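**Plan**

- Unit 1 is the cis-2,3 flavanone carrying the 4-methoxyphenyl group (unprimed atoms); unit 2 is the trans-2'',3'' flavanone carrying the 4-hydroxyphenyl group (double-primed atoms). The feature used: C4 and C4'' are aryl ketone carbons lying between ring A and C3/C3'', so each can enter as a ring A aldehyde carbon of reversed polarity, and the C3–C3'' bond joining the two rings C is what is left of an alkyne after two such additions.
- Retrosynthesis: the five O–benzyl bonds are cut first; then C4–C3 and C4''–C3'' (ring C of each unit) back to an alkyne bis-aldehyde; then the aryl ether bonds O1–C2 and O1''–C2'' back to a but-2-yne-1,4-diol and a salicylaldehyde; then C2–C3 and C2''–C3'' back to two benzaldehydes and trimethylsilylacetylene.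
- Forward: two alkynylations join the C2–C3–C3''–C2'' chain, a double Mitsunobu etherification attaches both rings A, ring C of unit 1 and then ring C of unit 2 close in one flask, and hydrogenolysis frees the five phenols.
- Stereochemistry: C2 and C2'' come from two ligand-controlled alkynylations of opposite sense, each carbinol being inverted in the Mitsunobu step; C3'' (trans ring closure) and C3 (kinetic cis protonation) are set in the key step under the control of C2'' and C2.

Key step: step 7

Assumption: (S,S)-ProPhenol is taken to give the (R)-carbinol of step 1 and (R,R)-ProPhenol the (S)-carbinol of step 3 (alkynyl ranks above aryl in both); the sense is to be checked on the first carbinol through its MTPA esters and the antipodes change places if it is the reverse. For the triazolium salt, the antipode matched to the unit 1 half is meant, and both antipodes are to be tried to find it.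

Step 1
Reactants: 1 4-(benzyloxy)benzaldehyde; 2 trimethylsilylacetylene
Product: 3 (R)-1-[4-(benzyloxy)phenyl]-3-(trimethylsilyl)prop-2-yn-1-ol
Conditions: (S,S)-ProPhenol (10 mol%), Ph3PO (20 mol%), Me2Zn (3 equiv), 2 (3 equiv), toluene, 4 °C; aq NH4Cl
Reagents that add atoms: none
Why: Catalytic asymmetric alkynylation of an aryl aldehyde (zinc alkynylide addition under the dinuclear zinc–ProPhenol catalyst), in which the ligand pocket selects the aldehyde face and sets the later C2'' as (R); any shortfall in enantiomeric purity is removed as a diastereomer once the second center is in place.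

Step 2
Reactants: 3
Product: 5 (S)-({1-[4-(benzyloxy)phenyl]prop-2-yn-1-yl}oxy)(tert-butyl)dimethylsilane, via bis-silyl compound 4 (not isolated)
Conditions: TBSCl, imidazole, DMF, rt; then MeOH, K2CO3, rt
Reagents that add atoms: tert-butyldimethylsilyl chloride (TBSCl), CC(C)(C)[Si](C)(C)Cl
Why: O-silylation of the secondary alcohol followed by methanolysis of the alkynyl C–Si bond, which carbonate in methanol cleaves while the silyl ether stays; the stereocenter is untouched, and the descriptor changes from R to S only because ethynyl now ranks below aryl.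

Step 3
Reactants: 5; 6 4-methoxybenzaldehyde
Product: 7 (1S,4R)-4-[4-(benzyloxy)phenyl]-4-[(tert-butyldimethylsilyl)oxy]-1-(4-methoxyphenyl)but-2-yn-1-ol
Conditions: (R,R)-ProPhenol (20 mol%), Ph3PO (40 mol%), Me2Zn (2.5 equiv), 6 (2 equiv), toluene, 4 °C; aq NH4Cl
Reagents that add atoms: none
Why: The same asymmetric alkynylation with the antipodal ligand, so that catalyst control sets the later C2 in the sense opposite to step 1; the existing center sits at the far end of the linear alkyne and should not override the catalyst, and the minor diastereomer, which collects the errors of both alkynylations, is removed by chromatography.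

Step 4
Reactants: 7
Product: 8 (1S,4R)-4-[4-(benzyloxy)phenyl]-1-(4-methoxyphenyl)but-2-yne-1,4-diol
Conditions: TBAF (1.5 equiv), AcOH (1.5 equiv), THF, 0 °C to rt
Reagents that add atoms: none
Why: Fluoride cleavage of the silyl ether, buffered with acetic acid so that the base-sensitive but-2-yne-1,4-diol does not isomerise, while strong acid (Meyer–Schuster rearrangement of the 4-alkoxyphenyl propargylic carbinols) is avoided.

Step 5
Reactants: 9 2,4,6-trihydroxybenzaldehyde
Product: 10 2,4-bis(benzyloxy)-6-hydroxybenzaldehyde
Conditions: BnBr (2.0 equiv), K2CO3, DMF, 0 °C to rt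
Reagents that add atoms: benzyl bromide, BrCc1ccccc1
Why: Williamson etherification in which the 4-OH and one 2-OH are alkylated and the last hydroxyl, hydrogen-bonded to the formyl group and therefore the least nucleophilic, stays free.

Step 6
Reactants: 8; 10
Product: 11 2,2'-{[(1R,4S)-4-[4-(benzyloxy)phenyl]-1-(4-methoxyphenyl)but-2-yne-1,4-diyl]bis(oxy)}bis[4,6-bis(benzyloxy)benzaldehyde]
Conditions: 10 (2.4 equiv), PPh3 (2.6 equiv), DIAD (2.6 equiv), toluene, −20 to 0 °C
Reagents that add atoms: none
Why: Double Mitsunobu etherification, an SN2 displacement with inversion at both carbinol carbons by the acidic ortho-formyl phenol; there is no β-hydrogen, so elimination cannot compete, the non-polar solvent and low temperature hold back ionisation, and a center that loses its configuration gives a like-configured diastereomer that chromatography removes.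

Step 7
Reactants: 11
Product: 13 (2S,3S)-5,7-bis(benzyloxy)-3-{(2R,3S)-5,7-bis(benzyloxy)-2-[4-(benzyloxy)phenyl]-4-oxochroman-3-yl}-2-(4-methoxyphenyl)chroman-4-one (pentabenzyl ether of the target), via alkylidenechromanone aldehyde 12 (not isolated)
Conditions: cis-aminoindanol-derived N-mesityl triazolium chloride (20 mol%, the enantiomer matched to the unit 1 half), K2CO3 (40 mol%), THF (0.02 M), 60 °C, argon
Reagents that add atoms: none
Why: The free carbene adds to the ring A aldehyde of unit 1 and the resulting hydroxy-enamine attacks the alkyne in a concerted ene-type step (C4–C3 forms while the O–H hydrogen passes to C3'', syn addition), a 6-exo-dig closure that gives ring C of unit 1 as the (E)-3-alkylidenechroman-4-one 12; the carbene then turns the second aldehyde into its acyl anion equivalent, which adds to the enone β-carbon C3'' in a 6-exo-trig Stetter closure of ring C of unit 2. The closest known reactions are the carbene-catalysed hydroacylation of unactivated alkynes by 2-(propargyloxy)benzaldehydes, with Stetter addition to the enone so formed, and the intramolecular Stetter reaction of salicylaldehyde-tethered enones. C3'' is controlled by C2'': allylic 1,3-strain holds the C2''–H bond in the plane of the enone, O1'' and the 4-benzyloxyphenyl group then lie on opposite faces, and attack from the face of the tether gives the trans-2'',3'' (diequatorial) ring. C3 is controlled by C2: the hydrogen passes from the tetrahedral adduct to the enol carbon on the face of the new C4''–C3'' bond, which is the face opposite the pseudo-axial 4-methoxyphenyl group, so the less stable cis-2,3 unit should result under kinetic control (the base is kept substoichiometric and heterogeneous so that no external proton shuttle overrides this transfer). The step needs the cascade to begin at the unit 1 aldehyde, because the ring closed first ends up cis and the ring closed second trans; the two halves of 11 have opposite configuration, so the chiral carbene meets them as a matched and a mismatched substrate, and the same opposite configuration puts both aryl groups on the face away from the Stetter attack, so that trans closure and cis protonation ask for the same approach.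

Step 8
Reactants: 13
Product: 14 (2S,3S)-5,7-dihydroxy-3-[(2R,3S)-5,7-dihydroxy-2-(4-hydroxyphenyl)-4-oxochroman-3-yl]-2-(4-methoxyphenyl)chroman-4-one
Conditions: H2 (1 atm), 10% Pd/C, EtOAc–MeOH (1:1), rt
Reagents that add atoms: none
Why: Hydrogenolysis of the five aryl benzyl ethers over palladium in a neutral medium, which leaves the aryl methyl ether alone and, with neither acid nor base present, should not epimerise the enolisable cis-2,3 unit; the reaction is stopped once five equivalents of hydrogen are taken up to spare the benzylic C2–O1 bonds.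

**Compound list**

1 | 4-(benzyloxy)benzaldehyde | O=Cc1ccc(OCc2ccccc2)cc1 | starting material
2 | trimethylsilylacetylene | C[Si](C)(C)C#C | starting material
3 | (R)-1-[4-(benzyloxy)phenyl]-3-(trimethylsilyl)prop-2-yn-1-ol | C[Si](C)(C)C#C[C@H](O)c1ccc(OCc2ccccc2)cc1 | intermediate
4 | (R)-tert-butyl({1-[4-(benzyloxy)phenyl]-3-(trimethylsilyl)prop-2-yn-1-yl}oxy)dimethylsilane (bis-silyl compound, formed and consumed in the flask of step 2) | C[Si](C)(C)C#C[C@H](O[Si](C)(C)C(C)(C)C)c1ccc(OCc2ccccc2)cc1 | intermediate
5 | (S)-({1-[4-(benzyloxy)phenyl]prop-2-yn-1-yl}oxy)(tert-butyl)dimethylsilane | C#C[C@H](O[Si](C)(C)C(C)(C)C)c1ccc(OCc2ccccc2)cc1 | intermediate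
6 | 4-methoxybenzaldehyde | COc1ccc(C=O)cc1 | starting material
7 | (1S,4R)-4-[4-(benzyloxy)phenyl]-4-[(tert-butyldimethylsilyl)oxy]-1-(4-methoxyphenyl)but-2-yn-1-ol | COc1ccc([C@H](O)C#C[C@H](O[Si](C)(C)C(C)(C)C)c2ccc(OCc3ccccc3)cc2)cc1 | intermediate
8 | (1S,4R)-4-[4-(benzyloxy)phenyl]-1-(4-methoxyphenyl)but-2-yne-1,4-diol (C1 carries the 4-methoxyphenyl group) | COc1ccc([C@H](O)C#C[C@H](O)c2ccc(OCc3ccccc3)cc2)cc1 | intermediate
9 | 2,4,6-trihydroxybenzaldehyde | O=Cc1c(O)cc(O)cc1O | starting material
10 | 2,4-bis(benzyloxy)-6-hydroxybenzaldehyde | O=Cc1c(O)cc(OCc2ccccc2)cc1OCc1ccccc1 | intermediate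
11 | 2,2'-{[(1R,4S)-4-[4-(benzyloxy)phenyl]-1-(4-methoxyphenyl)but-2-yne-1,4-diyl]bis(oxy)}bis[4,6-bis(benzyloxy)benzaldehyde] (C1 carries the 4-methoxyphenyl group) | COc1ccc([C@@H](Oc2cc(OCc3ccccc3)cc(OCc3ccccc3)c2C=O)C#C[C@@H](Oc2cc(OCc3ccccc3)cc(OCc3ccccc3)c2C=O)c2ccc(OCc3ccccc3)cc2)cc1 | intermediate
12 | (2R,3E)-5,7-bis(benzyloxy)-3-{(2R)-2-[4-(benzyloxy)phenyl]-2-[3,5-bis(benzyloxy)-2-formylphenoxy]ethylidene}-2-(4-methoxyphenyl)chroman-4-one (formed and consumed in the flask of step 7) | COc1ccc([C@H]2Oc3cc(OCc4ccccc4)cc(OCc4ccccc4)c3C(=O)/C2=C/[C@@H](Oc2cc(OCc3ccccc3)cc(OCc3ccccc3)c2C=O)c2ccc(OCc3ccccc3)cc2)cc1 | intermediate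
13 | (2S,3S)-5,7-bis(benzyloxy)-3-{(2R,3S)-5,7-bis(benzyloxy)-2-[4-(benzyloxy)phenyl]-4-oxochroman-3-yl}-2-(4-methoxyphenyl)chroman-4-one | COc1ccc([C@H]2Oc3cc(OCc4ccccc4)cc(OCc4ccccc4)c3C(=O)[C@H]2[C@@H]2C(=O)c3c(OCc4ccccc4)cc(OCc4ccccc4)cc3O[C@H]2c2ccc(OCc3ccccc3)cc2)cc1 | intermediate
14 | (2S,3S)-5,7-dihydroxy-3-[(2R,3S)-5,7-dihydroxy-2-(4-hydroxyphenyl)-4-oxochroman-3-yl]-2-(4-methoxyphenyl)chroman-4-one | COc1ccc([C@H]2Oc3cc(O)cc(O)c3C(=O)[C@H]2[C@@H]2C(=O)c3c(O)cc(O)cc3O[C@H]2c2ccc(O)cc2)cc1 | target

**Step count**

Total steps: 8. Longest linear sequence: 7 (steps 1, 2, 3, 4, 6, 7, 8); step 5 is a one-step side branch.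

**Steps most likely to fail**

Step 7. The carbene may begin at the unit 2 aldehyde because it discriminates the two halves too weakly, which would give the diastereomer with unit 1 trans and unit 2 cis. It may also add too slowly to the hindered, electron-rich aldehydes or to the alkyne flanked by two branched carbons. The base may shift the exocyclic double bond of the intermediate into the ring or epimerise C3 after closure. Fallback, setting out from 7 and returning at 12 and through it at 13: the two ring closures are run apart so that only the unit 1 aldehyde is present when the alkyne reacts. Mitsunobu etherification of the free carbinol of 7 with 10 should give the mono-aldehyde silyl ether F1. Carbene-catalysed alkyne hydroacylation (achiral N-mesityl triazolium salt, K2CO3, THF, 60 °C) can then only close ring C of unit 1 and should give the silyloxy alkylidenechromanone F2. TBAF buffered with AcOH should free the allylic alcohol F3. A second Mitsunobu reaction with 10 should then give 12 with inversion, now as an isolated compound; ionisation is held back because the allyl cation would be conjugated with the ketone. The intramolecular Stetter addition with the triazolium salt of step 7 should convert 12 into 13.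

Step 6. The oxyphosphonium intermediates of the two 4-alkoxyphenyl propargylic carbinols may ionise, with loss of configuration and C-alkylation of the phenol in place of clean inversion. Fallback, setting out from 1, 2 and 6 and returning at 11: the oxygen–aryl bond is made instead of the oxygen–carbinol bond, so that both carbinol carbons keep their configuration. Steps 1 to 4 are run with the two ProPhenol antipodes exchanged, which should give the mirror-image series:
- (S)-1-[4-(benzyloxy)phenyl]-3-(trimethylsilyl)prop-2-yn-1-ol F4;
- its bis-silyl derivative F5, formed in the flask;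
- the (R)-silyloxy alkyne F6;
- the (1R,4S)-monosilyl diol F7;
- the (1R,4S)-diol F8.

Commercial 2,4,6-trifluorobenzaldehyde and two equivalents of sodium benzyloxide (THF, 0 °C) should give 2,4-bis(benzyloxy)-6-fluorobenzaldehyde F9 by substitution para and then ortho to the formyl group. The dipotassium alkoxide of F8 (KHMDS, THF, −78 °C) is then arylated by F9 (2.2 equiv, −78 to 0 °C) in a nucleophilic aromatic substitution ortho to the formyl group, with retention at both carbinol carbons, which should give 11.

Step 8. Over-reduction may open the benzylic C2–O1 and C2''–O1'' ring bonds, or the debenzylation may stall at the hindered 5-O-benzyl groups and invite forcing conditions. Fallback, setting out from 13 and returning at 14: non-reductive debenzylation with BCl3 and pentamethylbenzene as benzyl cation scavenger in CH2Cl2 at −78 °C. This cleaves aryl benzyl ethers and should leave the aryl methyl ether and the C2–O1 bonds alone; no new compound arises (entry F0).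

**Further compounds**

F1 | step 7 | 2-{[(1R,4R)-4-[4-(benzyloxy)phenyl]-4-[(tert-butyldimethylsilyl)oxy]-1-(4-methoxyphenyl)but-2-yn-1-yl]oxy}-4,6-bis(benzyloxy)benzaldehyde | COc1ccc([C@@H](Oc2cc(OCc3ccccc3)cc(OCc3ccccc3)c2C=O)C#C[C@H](O[Si](C)(C)C(C)(C)C)c2ccc(OCc3ccccc3)cc2)cc1
F2 | step 7 | (2R,3E)-5,7-bis(benzyloxy)-3-{(2S)-2-[4-(benzyloxy)phenyl]-2-[(tert-butyldimethylsilyl)oxy]ethylidene}-2-(4-methoxyphenyl)chroman-4-one | COc1ccc([C@H]2Oc3cc(OCc4ccccc4)cc(OCc4ccccc4)c3C(=O)/C2=C/[C@H](O[Si](C)(C)C(C)(C)C)c2ccc(OCc3ccccc3)cc2)cc1
F3 | step 7 | (2R,3E)-5,7-bis(benzyloxy)-3-{(2S)-2-[4-(benzyloxy)phenyl]-2-hydroxyethylidene}-2-(4-methoxyphenyl)chroman-4-one | COc1ccc([C@H]2Oc3cc(OCc4ccccc4)cc(OCc4ccccc4)c3C(=O)/C2=C/[C@H](O)c2ccc(OCc3ccccc3)cc2)cc1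
F4 | step 6 | (S)-1-[4-(benzyloxy)phenyl]-3-(trimethylsilyl)prop-2-yn-1-ol | C[Si](C)(C)C#C[C@@H](O)c1ccc(OCc2ccccc2)cc1
F5 | step 6 | (S)-tert-butyl({1-[4-(benzyloxy)phenyl]-3-(trimethylsilyl)prop-2-yn-1-yl}oxy)dimethylsilane | C[Si](C)(C)C#C[C@@H](O[Si](C)(C)C(C)(C)C)c1ccc(OCc2ccccc2)cc1
F6 | step 6 | (R)-({1-[4-(benzyloxy)phenyl]prop-2-yn-1-yl}oxy)(tert-butyl)dimethylsilane | C#C[C@@H](O[Si](C)(C)C(C)(C)C)c1ccc(OCc2ccccc2)cc1
F7 | step 6 | (1R,4S)-4-[4-(benzyloxy)phenyl]-4-[(tert-butyldimethylsilyl)oxy]-1-(4-methoxyphenyl)but-2-yn-1-ol | COc1ccc([C@@H](O)C#C[C@@H](O[Si](C)(C)C(C)(C)C)c2ccc(OCc3ccccc3)cc2)cc1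
F8 | step 6 | (1R,4S)-4-[4-(benzyloxy)phenyl]-1-(4-methoxyphenyl)but-2-yne-1,4-diol | COc1ccc([C@@H](O)C#C[C@@H](O)c2ccc(OCc3ccccc3)cc2)cc1
F9 | step 6 | 2,4-bis(benzyloxy)-6-fluorobenzaldehyde | O=Cc1c(F)cc(OCc2ccccc2)cc1OCc1ccccc1
F0 | step 8 | none | none
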